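Remarks on the chemistry (assumptions)
- Germacrane numbering is used: ring C1–C10, C14 on C10, C15 on C4, lactone C12(=O)–O–C6 with the exo-methylene C11=C13, hydroxyls on C7 and C8, angelate on C9.
- L-Arabinose is used as its furanose, and its C1–C5 become C9–C5 of the target (sugar C2 → C8, C3 → C7, C4 → C6). Sugar C3 is re-made from a ketone.
- Hemiacetals 6, 30 and 36 are anomeric mixtures; their hemiacetal carbon is left undefined in the SMILES.

## Structural features

The target is a germacranolide: a ten-membered carbocycle (C1–C10) with a Z-trisubstituted C1=C10 olefin and an E-trisubstituted C4=C5 olefin, fused across C6–C7 to an α-methylene-γ-butyrolactone (C11=C13, C12 carbonyl, ring oxygen on C6). Four stereocentres stand in a row: C6 (S, allylic lactone oxygen), C7 (S, fully substituted, tertiary hydroxyl and C11), C8 (S, secondary hydroxyl) and C9 (R, allylic angelate next to the fully substituted C10). C6/C7 and C8/C9 are threo, C7/C8 is erythro, and C5 and C8 are cis on the lactone ring. The fragile groups are the acrylate lactone (Michael acceptor, reducible), the angelate (isomerises to the tiglate and can migrate to O8), the allylic C6–O bond and the 1(10),4-diene, which can cyclise across the ring in acid. The real difficulty is the medium ring with its Z-trisubstituted olefin directly beside the oxygenated C7–C9 array, together with the fully substituted C7 that must be set relative to C6 and C8. The key step exploits the fact that C9 is a secondary allylic carbinol bonded to the olefinic C10. Cutting C9–C10 gives a C9 aldehyde and a Z-alkenyl iodide at C10, so the Z geometry is made on an open chain and only carried through the ring closure. The C6–C8 oxygen pattern is that of an L-threo-pentos-3-ulose, which is pseudo-twofold symmetric, so L-arabinose can supply C6 and C8 whichever end of the sugar becomes C9.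

## Logic of the disconnections

43 ⇒ 42 ⇒ 39 + 40. The two acetal C–O bonds on O7/O8 and the C9–O acyl bond are cut last. The acyl group is put on while O7 and O8 are still tied together, so no choice between the C8 and C9 hydroxyls is needed. The forward steps must acylate a hindered allylic carbinol with retention and without Z-to-E isomerisation of the acyl group, and the final hydrolysis must spare the diene and the allylic C6–O bond.

39 ⇒ 38. The C9–C10 bond of the ten-membered ring is cut. The medium ring and its only ring-made stereocentre disappear, and what remains is an open chain on a rigid spiro lactone–dioxolane core in which C9 and C6 are cis on the dioxolane. The forward step must add an alkenyl metal to an aldehyde in the presence of an acrylate, keep the Z geometry and close a ten-membered ring at high dilution.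

38 ⇒ 37 ⇒ 34. The C9 carbonyl goes back to a silyl ether, and the lactone acyl C12–O6 bond and the C12 oxidation level are removed, which leaves a 2-methylene-1,4-diol. The acrylate is therefore absent during all hydride, organolithium and ylide chemistry. The forward oxidation must pick the primary allylic hydroxyl and close on O6 only; this is secured because O8 is held in the dioxolane and O9 is silylated.

34 ⇒ 33 ⇒ 31 ⇒ 30 ⇒ 29. These are protecting-group changes plus one ring–chain change. The O9 silyl ether and the O12 benzyl-type ether are taken off, the C9–O6 hemiacetal bond is re-formed, and the acetonide is moved back from O7/O8 to the anomeric O9/O8 position. In 29 the future aldehyde carbon is stored as a robust anomeric acetal and O6 is a ring oxygen, so neither needs a group of its own during chain building. The forward demand is a clean acetonide shift onto the all-cis 7,8-diol.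

29 ⇒ 23 + 24 + 25. The C1=C10 double bond is cut to a C1 aldehyde and a two-carbon iodo-ylide (27 and 28 form in the flask). This brings in C10, C14 and the iodine in one step, and it demands Z selectivity.

23 ⇒ 21 ⇒ 18 + 19. The C2–C3 bond is cut between a primary allylic bromide and a cyanomethyl anion (20). The nitrile is the aldehyde precursor, and the forward alkylation must go by direct displacement without allylic transposition.

18 ⇒ 16 ⇒ 15 ⇒ 14 + 13, and 14 ⇒ 12. The C4=C5 double bond is cut to a sugar C5 aldehyde and a stabilised ylide that carries C15, C4 and C3. This gives the E-trisubstituted olefin reliably, and the aldehyde must be used without epimerisation of the adjacent centre.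

12 ⇒ 11 ⇒ 9 + 10 (10 from 3). The C7–C11 bond is cut. The fully substituted carbinol comes from a bicyclic ketone whose two faces differ strongly, and C11–C13 arrive with C12 at the alcohol level. The forward addition must come from the convex face.

9 ⇒ 8 ⇒ 6 ⇒ 4 + 5 + 7, and 3 ⇒ 1 + 2. The ketone, the acetonide and the silyl ether are taken back to the sugar, whose C2 and C4 already carry the configurations of C8 and C6.

## Other disconnections considered

Alternative 1: The cut is the O6–C10 bond of a pyranone and, behind it, the furan ring of the 5-methylfuran-2-yl carbinol A1, so C6–C10 come from a furan. The forward key step is the oxidative ring expansion of A1 (N-bromosuccinimide in buffered aqueous THF, or VO(acac)2 with t-BuOOH) to pyranone A2, which holds C6, a C7 ketone, a C8=C9 enone and C10 as a methyl-bearing hemiketal.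
- In its favour: the step is very well precedented, A1 is available by catalytic asymmetric reduction, and C10 arrives with its methyl group. On precedent of the key step and on the cost of the first five carbons it is the better plan.
- Against it here: C7, C8 and C9 would all still have to be set on A2 (addition to the C7 ketone for the quaternary carbinol, oxygenation of the enone with the 8,9-threo and 7,8-erythro relationships), controlled only by C6 and the anomeric centre. The hemiketal would later have to be opened to a methyl ketone, from which the Z-trisubstituted C1=C10 olefin would have to be made, the very problem the chosen plan avoids with a preformed Z-iodoalkene.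
- Comparison: structurally it carries less stereochemistry from the start; mechanistically its key step is safer; in step economy it would gain early and lose later.

Alternative 2: The cut is the C2–C3 bond between two allylic carbons, with C5–C10 taken from D-galactose A3, whose C2–C5 match C6–C9. The forward key step would be the attack of the C3 carbanion of an E-allylic phenyl sulfone (KN(SiMe3)2, high dilution) on a Z-allylic bromide at C2, giving the ten-membered sulfone A4.
- In its favour: all four stereocentres, C9 included, would be fixed before the ring is closed, so no stereocentre is made in the macrocyclisation. On this point it is better than the chosen plan, whose C9 selectivity is its weakest point. The bond formed is an unhindered sp3–sp3 bond far from the crowded array, and sulfone closures of ten-membered rings are established. The Z-olefin is also set before ring closure, which equals the chosen plan.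
- Against it here: the sulfone would have to be removed reductively beside an allylic C6–O bond; the Z-allylic bromide is prone to isomerisation and transposition; and the lactone would still have to be built on the medium ring from the silylalkyne.
- Comparison: with its extra protecting groups (benzyl-type ether, two silyl groups, acetonide) it should be longer.

Alternative 3: The cuts are O6–C12 and C11–C12 of the lactone, with carbon monoxide as C12 and the C8/C9 diol taken from diethyl D-tartrate A5. The forward key step would be the cyclocarbonylation of the C7 ethynyl group and the C6 hydroxyl on the preformed ten-membered ring (PdCl2, SnCl2, PPh3, CO) to the lactone A6.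
- In its favour: the acrylate would appear last and never meet hydrides, ylides or organometals. Here it is better than the chosen plan, which has to carry a masked diol, two extra protecting groups and an oxidation. C9 would come from the chiral pool, again a point in its favour, and the lactone closure is atom-economic.
- Against it here: the macrocycle would have to be closed by another, unspecified C–C bond. C6 and C7 are not supplied by A5 and would need acyclic control. Lewis-acidic SnCl2 and divalent palladium at about 75 °C would meet the acid-sensitive diene and a free allylic C6 hydroxyl. After hydrolysis of the 8,9-acetonide of A6 the C8 and C9 hydroxyls would have to be told apart for angeloylation, which the chosen plan avoids.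
- Comparison: on step economy the two plans should be similar.

Key step: step 19

## Route

Step 1
Reactants: 1 2-bromoprop-2-en-1-ol; 2 4-methoxybenzyl chloride
Product: 3 1-{[(2-bromoprop-2-en-1-yl)oxy]methyl}-4-methoxybenzene (2-bromoallyl PMB ether)
Conditions: NaH, n-Bu4NI (cat.), THF, 0 °C to rt
Reagents that add atoms: 4-methoxybenzyl chloride (2), COc1ccc(CCl)cc1
Why: Williamson ether synthesis on a primary allylic alkoxide; the vinylic bromide does not react under these conditions.

Step 2
Reactants: 4 L-arabinose; 5 tert-butyl(chloro)diphenylsilane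
Product: 6 5-O-(tert-butyldiphenylsilyl)-L-arabinofuranose (α/β mixture)
Conditions: imidazole, DMF, 0 °C to rt
Reagents that add atoms: tert-butyl(chloro)diphenylsilane (5), CC(C)(C)[Si](Cl)(c1ccccc1)c1ccccc1
Why: Selective silylation of a primary hydroxyl: only the furanose tautomers have one, and mutarotation feeds them as they are consumed. Sugar C2 and C4 (later C8 and C6) are untouched.

Step 3
Reactants: 6 5-O-(tert-butyldiphenylsilyl)-L-arabinofuranose; 7 2,2-dimethoxypropane
Product: 8 5-O-(tert-butyldiphenylsilyl)-1,2-O-isopropylidene-β-L-arabinofuranose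
Conditions: TsOH (cat.), acetone, rt
Reagents that add atoms: 2,2-dimethoxypropane (7), COC(C)(C)OC
Why: Acid-catalysed acetonide formation; on the furanose only O1 and O2 can be cis (β-anomer), while O3 is trans to O2 and stays free for oxidation.

Step 4
Reactants: 8 5-O-(tert-butyldiphenylsilyl)-1,2-O-isopropylidene-β-L-arabinofuranose
Product: 9 5-O-(tert-butyldiphenylsilyl)-1,2-O-isopropylidene-β-L-threo-pentofuranos-3-ulose
Conditions: Dess–Martin periodinane, CH2Cl2, rt
Reagents that add atoms: none
Why: Dess–Martin oxidation of the secondary alcohol under non-basic conditions, so the two α-centres are not epimerised; the old C3 stereocentre is erased on purpose.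

Step 5
Reactants: 9 5-O-(tert-butyldiphenylsilyl)-1,2-O-isopropylidene-β-L-threo-pentofuranos-3-ulose; 3 2-bromoallyl PMB ether
Product: 11 5-O-(tert-butyldiphenylsilyl)-1,2-O-isopropylidene-3-C-{3-[(4-methoxybenzyl)oxy]prop-1-en-2-yl}-β-L-lyxofuranose (3-OH cis to O2), via alkenyllithium 10 (not isolated)
Conditions: 3, t-BuLi (2 equiv), Et2O, −78 °C; then 9, THF, −78 °C; H2O
Reagents that add atoms: 2-bromoallyl PMB ether (3), C=C(Br)COCc1ccc(OC)cc1
Why: Bromine–lithium exchange, then 1,2-addition of the alkenyllithium to the ketone. The reagent enters from the convex face, opposite the cis-fused 1,2-acetonide and the C4 side chain, so the new hydroxyl is cis to O2 (L-lyxo) and the carbinol carbon has the 7S configuration of the target.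

Step 6
Reactants: 11 the silyl ether from step 5
Product: 12 1,2-O-isopropylidene-3-C-{3-[(4-methoxybenzyl)oxy]prop-1-en-2-yl}-β-L-lyxofuranose
Conditions: n-Bu4NF, THF, 0 °C to rt
Reagents that add atoms: none
Why: Fluoride cleavage of the silyl ether; acetonide, PMB ether and tertiary alcohol are inert.

Step 7
Reactants: 12 the diol from step 6; 13 ethyl 2-(triphenylphosphoranylidene)propanoate
Product: 15 ethyl (E)-enoate in which sugar C5 is the β-carbon of a 2-methylacrylate (target C5=C4(C15)–C3), via aldehyde 14 (not isolated)
Conditions: Dess–Martin periodinane, CH2Cl2, 0 °C to rt; then 13, rt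
Reagents that add atoms: ethyl 2-(triphenylphosphoranylidene)propanoate (13), CCOC(=O)C(C)=P(c1ccccc1)(c1ccccc1)c1ccccc1
Why: Oxidation of the only primary alcohol and Wittig olefination of the crude α-alkoxy aldehyde in the same flask, which avoids epimerisation at sugar C4. The stabilised, α-branched ylide gives the E-trisubstituted olefin.

Step 8
Reactants: 15 the E-enoate
Product: 16 (E)-allylic alcohol (C3–OH)
Conditions: i-Bu2AlH (3.5 equiv), CH2Cl2, −78 °C; aq. potassium sodium tartrate
Reagents that add atoms: none
Why: 1,2-Reduction of the conjugated ester by diisobutylaluminium hydride; the olefin geometry is kept and the acetonide is stable at −78 °C.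

Step 9
Reactants: 16 the allylic alcohol; 17 tetrabromomethane
Product: 18 (E)-allylic bromide (C3–Br)
Conditions: PPh3, 2,6-lutidine, CH2Cl2, 0 °C
Reagents that add atoms: tetrabromomethane (17), BrC(Br)(Br)Br
Why: Appel bromination of the primary allylic alcohol by SN2 displacement of the oxyphosphonium ion; the hindered tertiary alcohol does not react at 0 °C.

Step 10
Reactants: 18 the allylic bromide; 19 acetonitrile
Product: 21 nitrile with the chain (E)-CH=C(CH3)CH2CH2CN on sugar C4, via (cyanomethyl)lithium 20 (not isolated)
Conditions: 19, n-BuLi (3 equiv each), THF, −78 °C; then 18, −78 to −30 °C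
Reagents that add atoms: acetonitrile (19), CC#N
Why: SN2 alkylation of lithioacetonitrile at the unhindered CH2 terminus of the allylic bromide forms C2–C3 without allylic transposition; one equivalent of the reagent is spent on the tertiary hydroxyl.

Step 11
Reactants: 21 the nitrile; 22 water
Product: 23 aldehyde with the chain (E)-CH=C(CH3)CH2CH2CHO (C1 aldehyde)
Conditions: i-Bu2AlH, CH2Cl2, −78 °C; then aq. potassium sodium tartrate, pH 5 buffer, 0 °C
Reagents that add atoms: water (22), O
Why: Diisobutylaluminium hydride adds once to the nitrile and stops at the N-aluminio imine, which is hydrolysed to the aldehyde on work-up.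

Step 12
Reactants: 23 the aldehyde; 24 ethyltriphenylphosphonium iodide; 25 iodine
Product: 29 (Z)-iodoalkene: 1,2-O-isopropylidene-β-L-lyxofuranose with the tertiary 3-OH and 3-C-[3-(PMB-oxy)prop-1-en-2-yl] group and, on C4, the (1E,5Z)-6-iodo-2-methylhepta-1,5-dien-1-yl chain, via ethylidenetriphenylphosphorane 26 (not isolated), via (1-iodoethyl)triphenylphosphonium iodide 27 (not isolated), via (1-iodoethylidene)triphenylphosphorane 28 (not isolated)
Conditions: 24, n-BuLi, THF, rt; 25, −78 °C; NaN(SiMe3)2, −20 °C; then 23, −78 to −20 °C
Reagents that add atoms: ethyltriphenylphosphonium iodide (24), CC[P+](c1ccccc1)(c1ccccc1)c1ccccc1.[I-]; iodine (25), II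
Why: Stork–Zhao iodo-olefination: the non-stabilised α-iodo ylide reacts under kinetic control through the cis-oxaphosphetane, which places iodine cis to the chain and gives the Z-2-iodoalkene (later C1=C10 with C14).

Step 13
Reactants: 29 the (Z)-iodoalkene
Product: 30 2,3-O-isopropylidene lactol (L-lyxofuranose with free anomeric OH; sugar C1 = target C9)
Conditions: camphorsulfonic acid (cat.), acetone, rt
Reagents that add atoms: none
Why: Acid-catalysed acetal migration: with O1, O2 and O3 all cis, the isopropylidene group moves from the anomeric 1,2-position to the 2,3-diol, the arrangement that lyxo- and manno-furanoses take under equilibrating acetonation. This ties O7 to O8 and frees C9 as a hemiacetal.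

Step 14
Reactants: 30 the lactol
Product: 31 open-chain diol (primary C9–OH, secondary allylic C6–OH) with the 7,8-acetonide
Conditions: NaBH4, MeOH, 0 °C
Reagents that add atoms: none
Why: Borohydride reduction of the hemiacetal through its open hydroxy-aldehyde form; vinyl iodide, olefins and PMB ether are inert.

Step 15
Reactants: 31 the diol; 32 chlorotriethylsilane
Product: 33 9-O-triethylsilyl ether of 31
Conditions: imidazole, CH2Cl2, −20 °C
Reagents that add atoms: chlorotriethylsilane (32), CC[Si](Cl)(CC)CC
Why: Selective silylation of the primary hydroxyl; the secondary C6 hydroxyl sits between the fully substituted C7 and the olefin and is left free.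

Step 16
Reactants: 33 the silyl ether
Product: 34 2-methylene-1,4-diol (primary allylic C12–OH and C6–OH)
Conditions: DDQ, CH2Cl2/pH 7 buffer, 0 °C
Reagents that add atoms: none
Why: Oxidative cleavage of the p-methoxybenzyl ether by DDQ under buffered conditions, which keeps the triethylsilyl ether and the acetonide.

Step 17
Reactants: 34 the 2-methylene-1,4-diol
Product: 37 α-methylene-γ-butyrolactone with the 7,8-acetonide and 9-O-triethylsilyl ether, via hydroxy enal 35 (not isolated), via 2-methylene lactol 36 (not isolated)
Conditions: TEMPO (cat.), PhI(OAc)2, CH2Cl2, rt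
Reagents that add atoms: none
Why: TEMPO/PhI(OAc)2 oxidative lactonisation of a 2-methylene-1,4-diol: the oxoammonium ion oxidises only the primary allylic alcohol, the enal is trapped by the C6 hydroxyl (O8 is blocked in the dioxolane, O9 is silylated) and the lactol is oxidised on. No stereocentre is touched.

Step 18
Reactants: 37 the lactone silyl ether
Product: 38 Z-iodoalkene aldehyde lactone 7,8-acetonide
Conditions: (COCl)2, DMSO, CH2Cl2, −78 to −40 °C; then i-Pr2NEt, −78 to −20 °C
Reagents that add atoms: none
Why: Swern oxidation that converts a primary triethylsilyl ether directly into the aldehyde (chloride-assisted loss of the silyl group from the O-silylated alkoxysulfonium ion, then ylide fragmentation). Hünig base and low temperature protect the α-oxygenated C8 centre.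

Step 19
Reactants: 38 Z-iodoalkene aldehyde lactone 7,8-acetonide
Product: 39 9-hydroxy germacranolide 7,8-acetonide (9R)
Conditions: CrCl2 (20 mol %), NiCl2(dme) (2 mol %), Cp2ZrCl2 (1.2 equiv), n-Bu4NBr, DMF, undivided cell, Al anode, Ni-foam cathode, constant current, rt; 38 added slowly (about 2 mM)
Reagents that add atoms: none
Why: Proposed new method: the cathode reduces trivalent to divalent chromium, divalent chromium reduces NiCl2 to zerovalent nickel, which inserts into the C10–I bond with retention of the Z geometry and passes the alkenyl group to trivalent chromium; the alkenylchromium adds to the C9 aldehyde and Cp2ZrCl2 takes over the alkoxide so that chromium returns to the cycle. The closest known reactions are the stoichiometric Nozaki–Hiyama–Kishi macrocyclisation of iodoalkenyl aldehydes and the chromium-catalysed electroreductive intermolecular coupling of alkenyl halides with aldehydes. The ten-membered ring closes in a 10-exo-trig mode, the carbonyl oxygen staying outside the new ring. C9 is the only new stereocentre and is controlled by C8 inside the cis-fused dioxolane, which holds the formyl group cis to C6. With the forming bond anti to the C8–O bond and the chromium-bound oxygen turned to the periphery (the aldehyde hydrogen next to the fully substituted C7), the exposed face leads to the 8,9-threo (9R) alcohol, which is the selectivity the step needs. The step also needs reaction at the aldehyde and not at the acrylate, and ring closure instead of oligomerisation; the carbonyl-selective alkenylchromium, the mild potential of the chromium couple and slow addition at high dilution secure this.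

Step 20
Reactants: 39 9-hydroxy germacranolide 7,8-acetonide; 40 angelic acid
Product: 42 9-O-angeloyl germacranolide 7,8-acetonide, via angelic 2,4,6-trichlorobenzoic anhydride 41 (not isolated)
Conditions: 40, 2,4,6-trichlorobenzoyl chloride, Et3N, toluene, rt; then 39, 75 °C
Reagents that add atoms: angelic acid (40), C/C=C(/C)C(=O)O
Why: Yamaguchi-type mixed-anhydride acylation without a nucleophilic catalyst: the shielded aroyl carbonyl directs the alcohol to the angeloyl carbonyl, and leaving out DMAP avoids isomerisation to the tiglate. C9 keeps its configuration.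

Step 21
Reactants: 42 9-O-angeloyl germacranolide 7,8-acetonide
Product: 43 target, (6S,7S,8S,9R)-9-angeloyloxy-7,8-dihydroxygermacra-1(10)Z,4E,11(13)-trien-12,6-olide
Conditions: AcOH/H2O (4:1), 40 °C
Reagents that add atoms: none
Why: Acid-catalysed acetal hydrolysis under dilute, weakly acidic conditions; ionisation at the tertiary allylic C7–O is disfavoured by the electron-poor C11=C13, and the angelate is stable to dilute acid.

## Compound list

1 | 2-bromoprop-2-en-1-ol | C=C(Br)CO | starting material
2 | 4-methoxybenzyl chloride | COc1ccc(CCl)cc1 | starting material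
3 | 1-{[(2-bromoprop-2-en-1-yl)oxy]methyl}-4-methoxybenzene | C=C(Br)COCc1ccc(OC)cc1 | intermediate
4 | L-arabinose | O=C[C@H](O)[C@@H](O)[C@@H](O)CO | starting material
5 | tert-butyl(chloro)diphenylsilane | CC(C)(C)[Si](Cl)(c1ccccc1)c1ccccc1 | starting material
6 | 5-O-(tert-butyldiphenylsilyl)-L-arabinofuranose (anomers) | CC(C)(C)[Si](c1ccccc1)(c1ccccc1)OC[C@@H]1OC(O)[C@H](O)[C@H]1O | intermediate
7 | 2,2-dimethoxypropane | COC(C)(C)OC | starting material
8 | 5-O-(tert-butyldiphenylsilyl)-1,2-O-isopropylidene-β-L-arabinofuranose | CC(C)(C)[Si](c1ccccc1)(c1ccccc1)OC[C@@H]1O[C@@H]2OC(C)(C)O[C@@H]2[C@H]1O | intermediate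
9 | 5-O-(tert-butyldiphenylsilyl)-1,2-O-isopropylidene-β-L-threo-pentofuranos-3-ulose | CC(C)(C)[Si](c1ccccc1)(c1ccccc1)OC[C@@H]1O[C@@H]2OC(C)(C)O[C@@H]2C1=O | intermediate
10 | {3-[(4-methoxybenzyl)oxy]prop-1-en-2-yl}lithium | [Li]C(=C)COCc1ccc(OC)cc1 | intermediate
11 | 5-O-(tert-butyldiphenylsilyl)-1,2-O-isopropylidene-3-C-{3-[(4-methoxybenzyl)oxy]prop-1-en-2-yl}-β-L-lyxofuranose | CC(C)(C)[Si](c1ccccc1)(c1ccccc1)OC[C@@H]1O[C@@H]2OC(C)(C)O[C@@H]2[C@@]1(O)C(=C)COCc1ccc(OC)cc1 | intermediate
12 | 1,2-O-isopropylidene-3-C-{3-[(4-methoxybenzyl)oxy]prop-1-en-2-yl}-β-L-lyxofuranose | OC[C@@H]1O[C@@H]2OC(C)(C)O[C@@H]2[C@@]1(O)C(=C)COCc1ccc(OC)cc1 | intermediate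
13 | ethyl 2-(triphenylphosphoranylidene)propanoate | CCOC(=O)C(C)=P(c1ccccc1)(c1ccccc1)c1ccccc1 | starting material
14 | 1,2-O-isopropylidene-3-C-{3-[(4-methoxybenzyl)oxy]prop-1-en-2-yl}-β-L-lyxo-pentodialdo-1,4-furanose | O=C[C@@H]1O[C@@H]2OC(C)(C)O[C@@H]2[C@@]1(O)C(=C)COCc1ccc(OC)cc1 | intermediate
15 | ethyl (E)-2-methylprop-2-enoate carrying the furanose of 12 at its β-carbon (former sugar C5) | CCOC(=O)/C(C)=C/[C@@H]1O[C@@H]2OC(C)(C)O[C@@H]2[C@@]1(O)C(=C)COCc1ccc(OC)cc1 | intermediate
16 | (E)-allylic alcohol from 15 (C3–OH) | OC/C(C)=C/[C@@H]1O[C@@H]2OC(C)(C)O[C@@H]2[C@@]1(O)C(=C)COCc1ccc(OC)cc1 | intermediate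
17 | tetrabromomethane | BrC(Br)(Br)Br | starting material
18 | (E)-allylic bromide from 16 (C3–Br) | BrC/C(C)=C/[C@@H]1O[C@@H]2OC(C)(C)O[C@@H]2[C@@]1(O)C(=C)COCc1ccc(OC)cc1 | intermediate
19 | acetonitrile | CC#N | starting material
20 | (cyanomethyl)lithium | [Li]CC#N | intermediate
21 | nitrile, chain (E)-CH=C(CH3)CH2CH2CN on sugar C4 | N#CCC/C(C)=C/[C@@H]1O[C@@H]2OC(C)(C)O[C@@H]2[C@@]1(O)C(=C)COCc1ccc(OC)cc1 | intermediate
22 | water | O | starting material
23 | aldehyde, chain (E)-CH=C(CH3)CH2CH2CHO on sugar C4 | O=CCC/C(C)=C/[C@@H]1O[C@@H]2OC(C)(C)O[C@@H]2[C@@]1(O)C(=C)COCc1ccc(OC)cc1 | intermediate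
24 | ethyltriphenylphosphonium iodide | CC[P+](c1ccccc1)(c1ccccc1)c1ccccc1.[I-] | starting material
25 | iodine | II | starting material
26 | ethylidenetriphenylphosphorane | CC=P(c1ccccc1)(c1ccccc1)c1ccccc1 | intermediate
27 | (1-iodoethyl)triphenylphosphonium iodide | CC(I)[P+](c1ccccc1)(c1ccccc1)c1ccccc1.[I-] | intermediate
28 | (1-iodoethylidene)triphenylphosphorane | CC(I)=P(c1ccccc1)(c1ccccc1)c1ccccc1 | intermediate
29 | (Z)-iodoalkene, 1,2-O-isopropylidene-β-L-lyxofuranose with the (1E,5Z)-6-iodo-2-methylhepta-1,5-dien-1-yl chain on C4 | C/C(I)=C/CC/C(C)=C/[C@@H]1O[C@@H]2OC(C)(C)O[C@@H]2[C@@]1(O)C(=C)COCc1ccc(OC)cc1 | intermediate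
30 | 2,3-O-isopropylidene lactol isomer of 29 (anomers) | C/C(I)=C/CC/C(C)=C/[C@@H]1OC(O)[C@@H]2OC(C)(C)O[C@]12C(=C)COCc1ccc(OC)cc1 | intermediate
31 | open-chain diol (C9–OH, C6–OH), 7,8-acetonide, PMB ether on O12 | C/C(I)=C/CC/C(C)=C/[C@H](O)[C@@]1(C(=C)COCc2ccc(OC)cc2)OC(C)(C)O[C@H]1CO | intermediate
32 | chlorotriethylsilane | CC[Si](Cl)(CC)CC | starting material
33 | 9-O-triethylsilyl ether of 31 | C/C(I)=C/CC/C(C)=C/[C@H](O)[C@@]1(C(=C)COCc2ccc(OC)cc2)OC(C)(C)O[C@H]1CO[Si](CC)(CC)CC | intermediate
34 | 2-methylene-1,4-diol (C12–OH, C6–OH), 9-O-triethylsilyl, 7,8-acetonide | C/C(I)=C/CC/C(C)=C/[C@H](O)[C@@]1(C(=C)CO)OC(C)(C)O[C@H]1CO[Si](CC)(CC)CC | intermediate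
35 | hydroxy enal (C12 aldehyde, C6–OH) | C/C(I)=C/CC/C(C)=C/[C@H](O)[C@@]1(C(=C)C=O)OC(C)(C)O[C@H]1CO[Si](CC)(CC)CC | intermediate
36 | 2-methylene lactol (C12 hemiacetal with O6, anomers) | C=C1C(O)O[C@@H](/C=C(\C)CC/C=C(/C)I)[C@]12OC(C)(C)O[C@H]2CO[Si](CC)(CC)CC | intermediate
37 | α-methylene-γ-butyrolactone, 7,8-acetonide, 9-O-triethylsilyl ether | C=C1C(=O)O[C@@H](/C=C(\C)CC/C=C(/C)I)[C@]12OC(C)(C)O[C@H]2CO[Si](CC)(CC)CC | intermediate
38 | Z-iodoalkene aldehyde lactone 7,8-acetonide | C=C1C(=O)O[C@@H](/C=C(\C)CC/C=C(/C)I)[C@]12OC(C)(C)O[C@H]2C=O | intermediate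
39 | 9-hydroxy germacranolide 7,8-acetonide (9R) | C=C1C(=O)O[C@H]2/C=C(\C)CC/C=C(/C)[C@@H](O)[C@@H]3OC(C)(C)O[C@]123 | intermediate
40 | angelic acid, (Z)-2-methylbut-2-enoic acid | C/C=C(/C)C(=O)O | starting material
41 | angelic 2,4,6-trichlorobenzoic anhydride | C/C=C(/C)C(=O)OC(=O)c1c(Cl)cc(Cl)cc1Cl | intermediate
42 | 9-O-angeloyl germacranolide 7,8-acetonide | C=C1C(=O)O[C@H]2/C=C(\C)CC/C=C(/C)[C@@H](OC(=O)/C(C)=C\C)[C@@H]3OC(C)(C)O[C@]123 | intermediate
43 | CNP0303917.1, (6S,7S,8S,9R)-9-angeloyloxy-7,8-dihydroxygermacra-1(10)Z,4E,11(13)-trien-12,6-olide | C=C1C(=O)O[C@H]2/C=C(\C)CC/C=C(/C)[C@@H](OC(=O)/C(C)=C\C)[C@H](O)[C@@]12O | target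

## Step count and least certain steps

Total: 21 steps. Longest linear sequence: 20 steps (steps 2–21, from 4 to 43); step 1 is a one-step branch.

Step 19 (key step). Most likely to go wrong: poor chromium turnover at the low concentration that ring closure needs, with reduction of the C–I bond or oligomerisation taking over; and attack on the other carbonyl face, because the intrinsic Felkin–Anh preference of an α-alkoxy aldehyde favours the 8,9-erythro alcohol and only the ring constraint argues for the threo one. Fallback (known chemistry): starting from 38, the classical Nozaki–Hiyama–Kishi closure with excess CrCl2 containing about 1 % NiCl2 in degassed DMSO at about 2 mM gives 39 directly. Should either closure favour the 9-epimeric alcohol F1, it is not lost: Mitsunobu esterification of F1 with 40 (PPh3, DIAD, toluene, 0 °C to rt) inverts C9 and comes back to the route at 42.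

Step 21. Most likely to go wrong: acid-induced transannular cyclisation of the 1(10),4-diene or ionisation at the allylic C6–O bond during acetonide hydrolysis, and migration of the angelate to the freed C8 hydroxyl. Fallback (change of protecting-group strategy): starting from 37, aqueous acetic acid removes acetonide and silyl ether before any medium ring exists and gives the triol lactone F2. TESOTf with 2,6-lutidine gives the tris(triethylsilyl) ether F3; Swern oxidation as in step 18 gives the 7,8-bis(silyloxy) aldehyde F4; ring closure as in step 19 gives the macrocyclic alcohol F5; acylation as in step 20 gives the angelate F6; and HF·pyridine in THF removes both silyl groups under nearly neutral conditions, coming back at 43.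

Step 13. Most likely to go wrong: sluggish opening of the robust anomeric acetonide under acid mild enough for the PMB ether and the allylic tertiary alcohol, so that the isomerisation stalls. Fallback: starting from 29, aqueous CF3CO2H in THF at 0 °C hydrolyses the 1,2-acetonide to the free lactol triol F7. This is then acetonated under equilibrating conditions (acetone, H2SO4 cat., CuSO4), the classical acetonation of an all-cis furanose triol, and comes back at 30.

Step 5. Most likely to go wrong: enolisation of the ketone by the alkenyllithium, or β-elimination of the reagent if it warms, giving low conversion; the facial selectivity is not in doubt. Fallback: starting from 9, isopropenylmagnesium bromide adds from the same face to give the isopropenyl carbinol F8. Allylic hydroxylation of its only allylic methyl group (SeO2 cat., t-BuOOH, CH2Cl2) gives the allylic alcohol F9, and 4-methoxybenzyl trichloroacetimidate with catalytic camphorsulfonic acid etherifies the primary hydroxyl, coming back at 11.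

## Further compounds

F1 | step 19 | 9-epi-39, (9S)-9-hydroxy germacranolide 7,8-acetonide | C=C1C(=O)O[C@H]2/C=C(\C)CC/C=C(/C)[C@H](O)[C@@H]3OC(C)(C)O[C@]123
F2 | step 21 | triol lactone (7,8,9-triol) | C=C1C(=O)O[C@@H](/C=C(\C)CC/C=C(/C)I)[C@@]1(O)[C@@H](O)CO
F3 | step 21 | 7,8,9-tris(triethylsilyl) ether of F2 | C=C1C(=O)O[C@@H](/C=C(\C)CC/C=C(/C)I)[C@@]1(O[Si](CC)(CC)CC)[C@@H](O[Si](CC)(CC)CC)CO[Si](CC)(CC)CC
F4 | step 21 | 7,8-bis(triethylsilyloxy) aldehyde | C=C1C(=O)O[C@@H](/C=C(\C)CC/C=C(/C)I)[C@@]1(O[Si](CC)(CC)CC)[C@@H](O[Si](CC)(CC)CC)C=O
F5 | step 21 | 9-hydroxy-7,8-bis(triethylsilyloxy) germacranolide | C=C1C(=O)O[C@H]2/C=C(\C)CC/C=C(/C)[C@@H](O)[C@H](O[Si](CC)(CC)CC)[C@@]12O[Si](CC)(CC)CC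
F6 | step 21 | 9-O-angeloyl-7,8-bis(triethylsilyloxy) germacranolide | C=C1C(=O)O[C@H]2/C=C(\C)CC/C=C(/C)[C@@H](OC(=O)/C(C)=C\C)[C@H](O[Si](CC)(CC)CC)[C@@]12O[Si](CC)(CC)CC
F7 | step 13 | free lactol triol from 29 (anomers) | C/C(I)=C/CC/C(C)=C/[C@@H]1OC(O)[C@H](O)[C@@]1(O)C(=C)COCc1ccc(OC)cc1
F8 | step 5 | 5-O-(tert-butyldiphenylsilyl)-1,2-O-isopropylidene-3-C-(prop-1-en-2-yl)-β-L-lyxofuranose | CC(C)(C)[Si](c1ccccc1)(c1ccccc1)OC[C@@H]1O[C@@H]2OC(C)(C)O[C@@H]2[C@@]1(O)C(C)=C
F9 | step 5 | 5-O-(tert-butyldiphenylsilyl)-1,2-O-isopropylidene-3-C-(3-hydroxyprop-1-en-2-yl)-β-L-lyxofuranose | CC(C)(C)[Si](c1ccccc1)(c1ccccc1)OC[C@@H]1O[C@@H]2OC(C)(C)O[C@@H]2[C@@]1(O)C(=C)CO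
A1 | alternative 1 | (5-methylfuran-2-yl) carbinol with silyloxymethyl group | Cc1ccc([C@@H](O)CO[Si](C)(C)C(C)(C)C)o1
A2 | alternative 1 | 2,6-trans-6-hydroxy-6-methyl-2-(silyloxymethyl)-2H-pyran-3(6H)-one | C[C@]1(O)C=CC(=O)[C@H](CO[Si](C)(C)C(C)(C)C)O1
A3 | alternative 2 | D-galactose | O=C[C@H](O)[C@@H](O)[C@@H](O)[C@H](O)CO
A4 | alternative 2 | ten-membered C3 sulfone with C7 alkynyl carbinol acetonide | COc1ccc(CO[C@H]2/C=C(\C)[C@@H](S(=O)(=O)c3ccccc3)C/C=C(/C)[C@@H](O[Si](C)(C)C(C)(C)C)[C@@H]3OC(C)(C)O[C@]23C#C[Si](C)(C)C)cc1
A5 | alternative 3 | diethyl D-tartrate | CCOC(=O)[C@@H](O)[C@H](O)C(=O)OCC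
A6 | alternative 3 | de-angeloyl target 8,9-acetonide | C=C1C(=O)O[C@H]2/C=C(\C)CC/C=C(/C)[C@H]3OC(C)(C)O[C@@H]3[C@@]12O
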